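Ring A (C4a, C5, C6, C7, C8, C8a) has its C8 oxygen para to C5, the carbon that bears the pyrone, and C5 sits between the C4a side chain and the C6 phenyl group. A 4-alkyl-2-silyloxybuta-1,3-diene and an aryl ynone give this ortho/para pattern, so ring A is cut at C6–C7 and C4a–C5.
Ring A is formed first: diene 7 (C7, C8, C8a, C4a and the C4–C1 chain with C3 already set) and 4-phenylbut-3-yn-2-one 8 (C5, C6, acetyl) undergo a Diels–Alder reaction, and DDQ aromatises the adduct.
The pyrone ring is formed second, from the C5 acetyl group (silyl enol ether plus malonyl dichloride) while C1 is still a tert-butyl ester, because a 3-silyloxy-1-tetralone would lose its C3 oxygen by E1cB elimination under enolate chemistry.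
Ring B is formed last by Friedel–Crafts acylation (C1–C8a). Buffered HF then removes all silyl groups.
C3 is bought in half-ester 1. Its acid arm becomes C1/C2 and its ester arm becomes C4/C4a, which leads to the (S) series.

Key step: step 5

Assumption: half-ester 1, an intermediate of statin manufacture, is bought as the single (R) enantiomer.
Abbreviations: TBS = tert-butyldimethylsilyl, TIPS = triisopropylsilyl, TMS = trimethylsilyl.

Step 1
Reactants: 1 (3R)-3-(TBS-oxy)-5-methoxy-5-oxopentanoic acid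
Product: 2 1-tert-butyl 5-methyl (3S)-3-(TBS-oxy)pentanedioate
Conditions: Cl3CC(=NH)OtBu (2 equiv), CH2Cl2–cyclohexane, rt
Reagents that add atoms: tert-butyl 2,2,2-trichloroacetimidate, CC(C)(C)OC(=N)C(Cl)(Cl)Cl
Why: Trichloroacetimidate esterification, in which the acid protonates the imidate and takes up the tert-butyl group under almost neutral conditions, so the silyl ether and methyl ester survive, the two arms now differ in size, and the descriptor changes from R to S only because the arm priorities swap.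

Step 2
Reactants: 2 1-tert-butyl 5-methyl (3S)-3-(TBS-oxy)pentanedioate
Product: 4 tert-butyl (3S)-3-(TBS-oxy)-5-oxopentanoate, via diisobutylaluminium hemiacetal 3 (not isolated)
Conditions: iBu2AlH (1.1 equiv), toluene, −78 °C; MeOH, then aq. potassium sodium tartrate
Reagents that add atoms: none
Why: Partial ester reduction with iBu2AlH, in which the open methyl ester reacts far faster than the tert-butyl ester and hemiacetal 3 holds at −78 °C until the quench, so reduction should stop at the aldehyde.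

Step 3
Reactants: 4 tert-butyl (3S)-3-(TBS-oxy)-5-oxopentanoate; 5 1-(triphenylphosphoranylidene)propan-2-one
Product: 6 tert-butyl (3S,5E)-3-(TBS-oxy)-7-oxooct-5-enoate
Conditions: THF, 50 °C
Reagents that add atoms: none
Why: Wittig olefination with a stabilised acyl ylide, which is E-selective and too weakly basic to eliminate the β-silyloxy group of the aldehyde.

Step 4
Reactants: 6 tert-butyl (3S,5E)-3-(TBS-oxy)-7-oxooct-5-enoate
Product: 7 tert-butyl (3S,5E)-3,7-bis(TBS-oxy)octa-5,7-dienoate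
Conditions: TBSOTf (1.2 equiv), Et3N (2 equiv), Et2O, −78 → 0 °C
Reagents that add atoms: tert-butyldimethylsilyl trifluoromethanesulfonate, CC(C)(C)[Si](C)(C)OS(=O)(=O)C(F)(F)F
Why: Soft enolisation, in which O-silylation of the enone is followed by kinetic removal of an α′-methyl proton rather than a γ proton, giving the cross-conjugated 2-silyloxydiene with the E alkene kept, while the low temperature and small excess of triflate spare the tert-butyl ester.

Step 5
Reactants: 7 tert-butyl (3S,5E)-3,7-bis(TBS-oxy)octa-5,7-dienoate; 8 4-phenylbut-3-yn-2-one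
Product: 10 tert-butyl (3S)-4-[2-acetyl-5-(TBS-oxy)-3-phenylphenyl]-3-(TBS-oxy)butanoate, via cyclohexa-1,4-diene cycloadduct 9 (not isolated)
Conditions: 8 (2 equiv), BHT (cat.), toluene (2 M), sealed tube, 150 °C; then dilute, 0 °C, DDQ (1.1 equiv), 0 °C → rt
Reagents that add atoms: none
Why: This is a thermal, concerted but asynchronous normal-electron-demand [4+2] cycloaddition in which the HOMO of 7 is largest at the CH2 terminus next to the silyloxy carbon (C7) and the LUMO of 8 is largest at the phenyl-bearing alkyne carbon (C6), so C6–C7 forms ahead of C4a–C5. The closest known reaction type is the Diels–Alder reaction of 2-silyloxybuta-1,3-dienes with acetylenic ketones and esters, followed by quinone dehydrogenation to aryl silyl ethers. Ring A closes intermolecularly as a six-membered carbocycle, four carbons (C7, C8, C8a, C4a) coming from the diene and two (C5, C6) from the alkyne, and the E alkene turns C4 outward so that the s-cis conformer is populated. The only new stereocentre, C4a of 9, needs no control because DDQ takes hydride from a doubly allylic position (C7 or C4a) and loss of the other hydrogen as a proton flattens it into arene 10, while C3 lies outside the reacting π system and keeps its configuration. The selectivity needed is regiochemical and the substrate secures it twice, since the C8 donor places the acetyl carbon para to itself and the C4a alkyl group places it ortho. Diene 7 is the limiting partner, so none remains to consume DDQ, and surplus 8 is inert to the quinone.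

Step 6
Reactants: 10 tert-butyl (3S)-4-[2-acetyl-5-(TBS-oxy)-3-phenylphenyl]-3-(TBS-oxy)butanoate
Product: 12 tert-butyl (3S)-3-(TBS-oxy)-4-{5-(TBS-oxy)-3-phenyl-2-[1-(TMS-oxy)ethenyl]phenyl}butanoate, via lithium enolate 11 (not isolated)
Conditions: LiN(SiMe3)2 (1.1 equiv), THF, −78 °C; Me3SiCl (1.3 equiv), −78 → 0 °C; pentane, cold aq. NaHCO3, used crude
Reagents that add atoms: chlorotrimethylsilane, C[Si](C)(C)Cl
Why: Kinetic enolate formation and O-silylation, in which the amide base removes a methyl proton of the twisted acetyl group, far more acidic than the α-CH2 of the tert-butyl ester, so the β-silyloxy ester is not enolised and cannot eliminate.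

Step 7
Reactants: 12 tert-butyl (3S)-3-(TBS-oxy)-4-{5-(TBS-oxy)-3-phenyl-2-[1-(TMS-oxy)ethenyl]phenyl}butanoate; 13 malonyl dichloride
Product: 15 tert-butyl (3S)-3-(TBS-oxy)-4-[5-(TBS-oxy)-2-(4-hydroxy-2-oxo-2H-pyran-6-yl)-3-phenylphenyl]butanoate, via 3,5-dioxopentanoyl chloride 14 (not isolated)
Conditions: 13 (1.1 equiv), Et2O, −78 °C → rt
Reagents that add atoms: none
Why: Claisen-type C-acylation of the enol ether at its unhindered CH2 terminus followed by enol lactonisation of 14, the known silyl enol ether–malonyl dichloride route to 6-aryl-4-hydroxy-2-pyrones, which needs no base.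

Step 8
Reactants: 15 tert-butyl (3S)-3-(TBS-oxy)-4-[5-(TBS-oxy)-2-(4-hydroxy-2-oxo-2H-pyran-6-yl)-3-phenylphenyl]butanoate
Product: 16 tert-butyl (3S)-3-(TBS-oxy)-4-{5-(TBS-oxy)-2-[2-oxo-4-(TIPS-oxy)-2H-pyran-6-yl]-3-phenylphenyl}butanoate
Conditions: TIPSCl (1.1 equiv), imidazole (2 equiv), CH2Cl2, 0 °C
Reagents that add atoms: chlorotriisopropylsilane, CC(C)[Si](Cl)(C(C)C)C(C)C
Why: O-silylation of the acidic vinylogous-acid hydroxyl, which masks the pyrone so that the acid activation in step 10 meets only one acidic OH and the nucleophilic pyrone is blocked from acylation.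

Step 9
Reactants: 16 tert-butyl (3S)-3-(TBS-oxy)-4-{5-(TBS-oxy)-2-[2-oxo-4-(TIPS-oxy)-2H-pyran-6-yl]-3-phenylphenyl}butanoate
Product: 18 (3S)-3-(TBS-oxy)-4-{5-(TBS-oxy)-2-[2-oxo-4-(TIPS-oxy)-2H-pyran-6-yl]-3-phenylphenyl}butanoic acid, via trimethylsilyl ester 17 (not isolated)
Conditions: Me3SiOTf (2.5 equiv), 2,6-lutidine (4 equiv), CH2Cl2, 0 °C → rt; pH 7 phosphate buffer
Reagents that add atoms: none
Why: Silyl-triflate-mediated tert-butyl ester cleavage (loss of isobutene from the O-silylated ester, buffered by lutidine), which avoids hydroxide and so keeps the base-labile aryl silyl ether and the β-silyloxy acid intact, and only the TMS ester hydrolyses on contact with the buffer.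

Step 10
Reactants: 18 (3S)-3-(TBS-oxy)-4-{5-(TBS-oxy)-2-[2-oxo-4-(TIPS-oxy)-2H-pyran-6-yl]-3-phenylphenyl}butanoic acid
Product: 20 (3S)-3,8-bis(TBS-oxy)-5-[2-oxo-4-(TIPS-oxy)-2H-pyran-6-yl]-6-phenyl-3,4-dihydronaphthalen-1(2H)-one, via acid chloride 19 (not isolated)
Conditions: Me2C=C(Cl)NMe2 (1.1 equiv), CH2Cl2, 0 °C; dilute to 0.01 M, SnCl4 (3 equiv), −78 → −30 °C; cold aq. NaHCO3
Reagents that add atoms: none
Why: Intramolecular Friedel–Crafts acylation after neutral acid chloride formation, closing six-membered ring B at C8a, the one unsubstituted carbon next to C4a, which is ortho to the C8 oxygen, para to the phenyl group and meta to the twisted pyrone, while low temperature and a cold quench guard the C3 silyloxy group against β-elimination.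

Step 11
Reactants: 20 (3S)-3,8-bis(TBS-oxy)-5-[2-oxo-4-(TIPS-oxy)-2H-pyran-6-yl]-6-phenyl-3,4-dihydronaphthalen-1(2H)-one
Product: 21 wailupemycin F, (3S)-3,8-dihydroxy-5-(4-hydroxy-2-oxo-2H-pyran-6-yl)-6-phenyl-3,4-dihydronaphthalen-1(2H)-one
Conditions: HF·pyridine, pyridine, THF, 0 °C → rt; pH 6 phosphate buffer
Reagents that add atoms: none
Why: Fluoride-mediated global desilylation in a mildly acidic buffered medium, which breaks only Si–O bonds so C3 keeps its configuration, and avoids the basic fluoride sources that would dehydrate the β-hydroxy ketone to a naphthol.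

Compound list
1 | (3R)-3-(tert-butyldimethylsilyloxy)-5-methoxy-5-oxopentanoic acid | OC(=O)C[C@@H](O[Si](C)(C)C(C)(C)C)CC(=O)OC | starting material
2 | 1-tert-butyl 5-methyl (3S)-3-(tert-butyldimethylsilyloxy)pentanedioate | CC(C)(C)OC(=O)C[C@@H](O[Si](C)(C)C(C)(C)C)CC(=O)OC | intermediate
3 | diisobutylaluminium hemiacetal of 2 at the methyl ester carbon (acetal carbon unassigned) | CC(C)(C)OC(=O)C[C@@H](O[Si](C)(C)C(C)(C)C)CC(OC)O[Al](CC(C)C)CC(C)C | intermediate
4 | tert-butyl (3S)-3-(tert-butyldimethylsilyloxy)-5-oxopentanoate | CC(C)(C)OC(=O)C[C@@H](O[Si](C)(C)C(C)(C)C)CC=O | intermediate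
5 | 1-(triphenylphosphoranylidene)propan-2-one | CC(=O)C=P(c1ccccc1)(c1ccccc1)c1ccccc1 | starting material
6 | tert-butyl (3S,5E)-3-(tert-butyldimethylsilyloxy)-7-oxooct-5-enoate | CC(C)(C)OC(=O)C[C@@H](O[Si](C)(C)C(C)(C)C)C/C=C/C(C)=O | intermediate
7 | tert-butyl (3S,5E)-3,7-bis(tert-butyldimethylsilyloxy)octa-5,7-dienoate | CC(C)(C)OC(=O)C[C@@H](O[Si](C)(C)C(C)(C)C)C/C=C/C(=C)O[Si](C)(C)C(C)(C)C | intermediate
8 | 4-phenylbut-3-yn-2-one | CC(=O)C#Cc1ccccc1 | starting material
9 | tert-butyl (3S)-4-[2-acetyl-5-(tert-butyldimethylsilyloxy)-3-phenylcyclohexa-2,5-dien-1-yl]-3-(tert-butyldimethylsilyloxy)butanoate (both ring C1 epimers) | CC(C)(C)OC(=O)C[C@@H](O[Si](C)(C)C(C)(C)C)CC1C=C(O[Si](C)(C)C(C)(C)C)CC(c2ccccc2)=C1C(C)=O | intermediate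
10 | tert-butyl (3S)-4-[2-acetyl-5-(tert-butyldimethylsilyloxy)-3-phenylphenyl]-3-(tert-butyldimethylsilyloxy)butanoate | CC(C)(C)OC(=O)C[C@@H](O[Si](C)(C)C(C)(C)C)Cc1cc(O[Si](C)(C)C(C)(C)C)cc(-c2ccccc2)c1C(C)=O | intermediate
11 | lithium enolate of 10 at the acetyl group | CC(C)(C)OC(=O)C[C@@H](O[Si](C)(C)C(C)(C)C)Cc1cc(O[Si](C)(C)C(C)(C)C)cc(-c2ccccc2)c1C(=C)[O-].[Li+] | intermediate
12 | tert-butyl (3S)-3-(tert-butyldimethylsilyloxy)-4-{5-(tert-butyldimethylsilyloxy)-3-phenyl-2-[1-(trimethylsilyloxy)ethenyl]phenyl}butanoate | CC(C)(C)OC(=O)C[C@@H](O[Si](C)(C)C(C)(C)C)Cc1cc(O[Si](C)(C)C(C)(C)C)cc(-c2ccccc2)c1C(=C)O[Si](C)(C)C | intermediate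
13 | malonyl dichloride | O=C(Cl)CC(=O)Cl | starting material
14 | tert-butyl (3S)-3-(tert-butyldimethylsilyloxy)-4-[5-(tert-butyldimethylsilyloxy)-2-(5-chloro-3,5-dioxopentanoyl)-3-phenylphenyl]butanoate | CC(C)(C)OC(=O)C[C@@H](O[Si](C)(C)C(C)(C)C)Cc1cc(O[Si](C)(C)C(C)(C)C)cc(-c2ccccc2)c1C(=O)CC(=O)CC(=O)Cl | intermediate
15 | tert-butyl (3S)-3-(tert-butyldimethylsilyloxy)-4-[5-(tert-butyldimethylsilyloxy)-2-(4-hydroxy-2-oxo-2H-pyran-6-yl)-3-phenylphenyl]butanoate | CC(C)(C)OC(=O)C[C@@H](O[Si](C)(C)C(C)(C)C)Cc1cc(O[Si](C)(C)C(C)(C)C)cc(-c2ccccc2)c1-c3cc(O)cc(=O)o3 | intermediate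
16 | tert-butyl (3S)-3-(tert-butyldimethylsilyloxy)-4-{5-(tert-butyldimethylsilyloxy)-2-[2-oxo-4-(triisopropylsilyloxy)-2H-pyran-6-yl]-3-phenylphenyl}butanoate | CC(C)(C)OC(=O)C[C@@H](O[Si](C)(C)C(C)(C)C)Cc1cc(O[Si](C)(C)C(C)(C)C)cc(-c2ccccc2)c1-c3cc(O[Si](C(C)C)(C(C)C)C(C)C)cc(=O)o3 | intermediate
17 | trimethylsilyl ester of acid 18 | C[Si](C)(C)OC(=O)C[C@@H](O[Si](C)(C)C(C)(C)C)Cc1cc(O[Si](C)(C)C(C)(C)C)cc(-c2ccccc2)c1-c3cc(O[Si](C(C)C)(C(C)C)C(C)C)cc(=O)o3 | intermediate
18 | (3S)-3-(tert-butyldimethylsilyloxy)-4-{5-(tert-butyldimethylsilyloxy)-2-[2-oxo-4-(triisopropylsilyloxy)-2H-pyran-6-yl]-3-phenylphenyl}butanoic acid | OC(=O)C[C@@H](O[Si](C)(C)C(C)(C)C)Cc1cc(O[Si](C)(C)C(C)(C)C)cc(-c2ccccc2)c1-c3cc(O[Si](C(C)C)(C(C)C)C(C)C)cc(=O)o3 | intermediate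
19 | acid chloride of 18 | ClC(=O)C[C@@H](O[Si](C)(C)C(C)(C)C)Cc1cc(O[Si](C)(C)C(C)(C)C)cc(-c2ccccc2)c1-c3cc(O[Si](C(C)C)(C(C)C)C(C)C)cc(=O)o3 | intermediate
20 | (3S)-3,8-bis(tert-butyldimethylsilyloxy)-5-[2-oxo-4-(triisopropylsilyloxy)-2H-pyran-6-yl]-6-phenyl-3,4-dihydronaphthalen-1(2H)-one | O=C1C[C@@H](O[Si](C)(C)C(C)(C)C)Cc2c1c(O[Si](C)(C)C(C)(C)C)cc(-c3ccccc3)c2-c4cc(O[Si](C(C)C)(C(C)C)C(C)C)cc(=O)o4 | intermediate
21 | wailupemycin F, (3S)-3,8-dihydroxy-5-(4-hydroxy-2-oxo-2H-pyran-6-yl)-6-phenyl-3,4-dihydronaphthalen-1(2H)-one | O=C1C[C@@H](O)Cc2c1c(O)cc(-c1ccccc1)c2-c1cc(O)cc(=O)o1 | target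

Total step count: 11. Longest linear sequence: 11 steps (1 → 21). Compounds 5, 8 and 13 are bought.

Steps most likely to fail

Risk 1 (step 5): the internal, phenyl-capped ynone may add slowly, so the silyl dienol ether could be lost by thermal decay or adventitious hydrolysis before it reacts. The fallback uses an alkene dienophile in a catalysed, stepwise annulation at low temperature, and it forms the same two bonds.
- Diene 7 and commercial (E)-4-phenylbut-3-en-2-one are combined with catalytic Tf2NH in CH2Cl2 at −78 °C.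
- The silylium species formed in the flask drives a Mukaiyama–Michael addition (C7 to C6). A second, ring-closing Michael addition (C5 to C4a) then gives the cyclohexene silyl enol ether F1 as a mixture of ring diastereomers.
- Excess DDQ in hot dioxane takes F1 through the cyclohexenone to the phenol F2.
- TBSCl and imidazole in CH2Cl2 bring the fallback back to the route at 10.

Risk 2 (step 10): the C3 silyloxy group may be lost by β-elimination from the Lewis-acid-bound acyl chloride or ketone, with aromatisation of ring B, and attack at the crowded C8a may be slow. Partial loss of the C8 or pyrone silyl group is harmless because step 11 removes them anyway. The fallback closes the ring at the aldehyde oxidation level through a metal phenolate, without strong acid.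
- Acid chloride 19, made as in step 10, is reduced with LiAlH(OtBu)3 in THF at −78 °C to the aldehyde F3.
- KHF2 in MeOH frees only the phenol and pyrone oxygens and gives the hydroxy aldehyde F4.
- EtMgBr (2 equiv) in CH2Cl2 forms the magnesium phenolate. It delivers the tethered aldehyde to C8a in an ortho-selective hydroxyalkylation and gives the C1 carbinol F5 (both C1 epimers).
- MnO2 oxidises the benzylic alcohol to the 8-hydroxy-1-tetralone F6.
- HF·pyridine, as in step 11, brings the fallback back to the route at 21.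

Risk 3 (step 7): the liberated HCl may protodesilylate the enol ether and malonyl dichloride may self-condense, so that the ketone is returned. The fallback builds the chain in two separate C–C bond formations, two carbons and then one.
- Ketone 10 is C-acetylated by soft enolisation (MgBr2·OEt2, iPr2NEt, 1-acetylbenzotriazole, CH2Cl2) to the 1,3-diketone F7.
- Its dianion (LiN(iPr)2, 2 equiv, THF, −78 → −20 °C) is carboxylated with CO2 at the terminal methyl group to the 3,5-dioxo acid F8.
- (CF3CO)2O in CH2Cl2 closes the enol lactone, and aqueous work-up brings the fallback back to the route at 15.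

Further compounds
F1 | step 5 | tert-butyl (3S)-4-[6-acetyl-3-(tert-butyldimethylsilyloxy)-5-phenylcyclohex-2-en-1-yl]-3-(tert-butyldimethylsilyloxy)butanoate (ring diastereomers) | CC(C)(C)OC(=O)C[C@@H](O[Si](C)(C)C(C)(C)C)CC1C=C(O[Si](C)(C)C(C)(C)C)CC(c2ccccc2)C1C(C)=O
F2 | step 5 | tert-butyl (3S)-4-(2-acetyl-5-hydroxy-3-phenylphenyl)-3-(tert-butyldimethylsilyloxy)butanoate | CC(C)(C)OC(=O)C[C@@H](O[Si](C)(C)C(C)(C)C)Cc1cc(O)cc(-c2ccccc2)c1C(C)=O
F3 | step 10 | (3S)-3-(tert-butyldimethylsilyloxy)-4-{5-(tert-butyldimethylsilyloxy)-2-[2-oxo-4-(triisopropylsilyloxy)-2H-pyran-6-yl]-3-phenylphenyl}butanal | O=CC[C@@H](O[Si](C)(C)C(C)(C)C)Cc1cc(O[Si](C)(C)C(C)(C)C)cc(-c2ccccc2)c1-c3cc(O[Si](C(C)C)(C(C)C)C(C)C)cc(=O)o3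
F4 | step 10 | (3S)-3-(tert-butyldimethylsilyloxy)-4-[5-hydroxy-2-(4-hydroxy-2-oxo-2H-pyran-6-yl)-3-phenylphenyl]butanal | O=CC[C@@H](O[Si](C)(C)C(C)(C)C)Cc1cc(O)cc(-c2ccccc2)c1-c3cc(O)cc(=O)o3
F5 | step 10 | 6-[(6S)-6-(tert-butyldimethylsilyloxy)-4,8-dihydroxy-2-phenyl-5,6,7,8-tetrahydronaphthalen-1-yl]-4-hydroxy-2H-pyran-2-one (both carbinol epimers) | OC1C[C@@H](O[Si](C)(C)C(C)(C)C)Cc2c1c(O)cc(-c3ccccc3)c2-c4cc(O)cc(=O)o4
F6 | step 10 | (3S)-3-(tert-butyldimethylsilyloxy)-8-hydroxy-5-(4-hydroxy-2-oxo-2H-pyran-6-yl)-6-phenyl-3,4-dihydronaphthalen-1(2H)-one | O=C1C[C@@H](O[Si](C)(C)C(C)(C)C)Cc2c1c(O)cc(-c3ccccc3)c2-c4cc(O)cc(=O)o4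
F7 | step 7 | tert-butyl (3S)-3-(tert-butyldimethylsilyloxy)-4-[5-(tert-butyldimethylsilyloxy)-2-(3-oxobutanoyl)-3-phenylphenyl]butanoate | CC(C)(C)OC(=O)C[C@@H](O[Si](C)(C)C(C)(C)C)Cc1cc(O[Si](C)(C)C(C)(C)C)cc(-c2ccccc2)c1C(=O)CC(C)=O
F8 | step 7 | 5-{2-[(2S)-4-tert-butoxy-2-(tert-butyldimethylsilyloxy)-4-oxobutyl]-4-(tert-butyldimethylsilyloxy)-6-phenylphenyl}-3,5-dioxopentanoic acid | CC(C)(C)OC(=O)C[C@@H](O[Si](C)(C)C(C)(C)C)Cc1cc(O[Si](C)(C)C(C)(C)C)cc(-c2ccccc2)c1C(=O)CC(=O)CC(=O)O
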